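One molar of reagent consumes one molar of whichever substrate it meets, so we count these flasks in molar of reagent.

all flasks: starting material 0.058 M
- Saturday's: reagent 0.087 M; second substrate 0.029 M (fed, over 30 s); third substrate 0.067 M; temperature −5 °C; run made earlier
- Monday's: reagent 0.087 M; second substrate 0.029 M (fed, over 30 s); third substrate 0.078 M; temperature 12 °C; run made earlier
- Tuesday's: reagent 0.087 M; second substrate 0.029 M (fed, over 30 s); third substrate 0.12 M; temperature −5 °C; run made earlier
- Friday's: reagent 0.14 M; second substrate 0.029 M (fed, over 30 s); third substrate 0.116 M; temperature 12 °C; run made earlier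
- dawn: reagent 0.200 M; second substrate 0.0290 M (fed, over 30 s); third substrate 0.0600 M; at 0 °C throughout; time 2.0 min
- spring: reagent 0.0870 M; second substrate 0.0290 M (fed, over 30 s); third substrate 0.116 M; at 0 °C until 30 s, from then on at 25 °C; time 2.0 min

| run | time / s | target / % | starting material / % |
|---|---|---|---|
| Saturday's | 12.0 | 2.1 | 97.1 |
| Saturday's | 25.0 | 5.3 | 94.4 |
| Saturday's | 40.0 | 8.5 | 92.5 |
| Saturday's | 50.0 | 8.4 | 91.7 |
| Saturday's | 60.0 | 9.8 | 88.4 |
| Monday's | 10.0 | 7.8 | 94.0 |
| Monday's | 15.0 | 11.7 | 88.0 |
| Monday's | 20.0 | 14.6 | 85.2 |
| Monday's | 30.0 | 17.7 | 80.9 |
| Tuesday's | 10.0 | 2.5 | 99.3 |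
| Tuesday's | 15.0 | 4.3 | 96.9 |
| Tuesday's | 30.0 | 6.1 | 93.4 |
| Tuesday's | 40.0 | 7.0 | 90.5 |
| Tuesday's | 60.0 | 11.1 | 90.8 |
| Friday's | 10.0 | 10.8 | 89.5 |
| Friday's | 15.0 | 17.3 | 84.3 |
| Friday's | 20.0 | 20.5 | 81.6 |
| Friday's | 30.0 | 25.5 | 72.6 |

(each reading ± 1 percentage point)

- the earlier runs were read with a standard deviation of 1 percentage point
- what may be going on: second substrate + reagent -> second product; starting material + reagent -> target; third substrate + reagent -> third product; third substrate -> decomposition product

- which of the two ends with the higher amount of target, in percent of the starting material charged ("neither" if they lie within 2 percentage points) (dawn / spring / neither)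
- target at the end, in percent of the starting material charged, dawn
- target at the end, in percent of the starting material charged, spring

The bench rule is pseudo-first-order: with reagent in excess, the logarithm of the fraction left grows with reagent concentration times time. Saturday's last reading has 88.4% of the starting material left after 60.0 s. Scaling that logarithm to dawn's reagent and time gives 43.3% target, and somewhat more for a bath warmer than Saturday's. Friday's reading of 72.6% left, scaled to spring's warm stretch, gives 45.0%, and again more at 25 °C, which is warmer than Friday's 12 °C.

The border of this rule is a ratio of charges. Spring has 0.429 and dawn 1.36 of reagent charged per substrate charged, and we call this ratio the reagent cover. Dawn's reagent exceeds the three charges, and it keeps 26.5% of itself once they are consumed, so the rule roughly stands there. In spring the reagent is the limiting reagent, so the rule fails. If second substrate takes its whole charge, 0.0580 M of reagent remains for 0.174 M of starting material and third substrate. Should both keep the same fraction left, 33.3% of each is converted. We set the rule's 45.0% aside for spring and commit to that last figure there, with dawn above 43.3%, so dawn ahead.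

The forecast also puts dawn ahead, with 45% for dawn and 30% for spring, the latter below our figure; its spring begins by “leaving about 0.043 M reagent against 0.105 M third substrate”.

The flasks give 49.9% for dawn and 44.5% for spring, so dawn ends higher.

    second substrate + reagent → second product (k = 0.242 /M/s, Ea = 42.0 kJ/mol)
    starting material + reagent → target (k = 0.0374 /M/s, Ea = 48.0 kJ/mol)
    third substrate + reagent → third product (k = 0.0175 /M/s, Ea = 44.0 kJ/mol)
    third substrate → decomposition product (k = 6.92 × 10⁻⁶ /s, Ea = 90.0 kJ/mol)
    (constants at 0 °C)

Spring, with its cover of 0.429, ends with 10.2% of its reagent left. The shrinking supply is a part of the reason it stops there: with the supply held, spring gives 83.8% and not 44.5%. Dawn stands at 49.9% through the time given together with its own shrinking supply of reagent: after 20.0 min it gives 98.1%, and with the supply held 59.2%. A flask like dawn kept at 25 °C shares dawn's cover of 1.36, and after 2.00 min it holds 38.0% of its reagent, above the 26.5% that its charges keep, with target at 94.0%.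

The readings were generated by integration for substances that don't exist, and the scatter is random.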